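**Retrosynthetic overview**
- The target ⇐ its 2'-O-allyl / 6-O-pivaloyl derivative; both groups come off in one pot at the end.
- The furan ring (C2=C3 bond) is the only ring formed; both benzene rings are bought. It is closed by the proposed new step: aryl acetal → α-methoxybenzyl-phosphonium ylide → intramolecular Wittig on the neighbouring aryl ester, so the acetal OMe becomes the C3–OMe.
- Acetal/ester precursor ⇐ prenylated salicylaldehyde (ring A) + 2-(allyloxy)-4-methoxybenzoyl chloride (ring B), by O-acylation then acetalisation.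
- Ring A ⇐ 5-bromo-2,4-dihydroxybenzaldehyde: selective 4-O-pivaloylation, then Stille prenylation at the brominated carbon (fixes the C5 regiochemistry).
- Ring B ⇐ 2-hydroxy-4-methoxybenzoic acid by O-allylation.

Assumption: the target has no stereocentre and its only non-aromatic C=C carries two identical methyl groups, so it is achiral; "single enantiomer" is taken to mean the constitution given, and no stereocontrol is needed.

**Route**

Step 1
Reactants: 1 5-bromo-2,4-dihydroxybenzaldehyde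
Product: 2 2-bromo-4-formyl-5-hydroxyphenyl pivalate (the 4-O-pivalate of 1)
Conditions: PivCl (1.05 equiv), Et3N (1.1 equiv), CH2Cl2, −20 → 0 °C
Reagents that add atoms: pivaloyl chloride, CC(C)(C)C(=O)Cl
Why: Chemoselective O-acylation (Einhorn-type): the 2-OH is tied up in a hydrogen bond to the formyl group, while the 4-OH (para to CHO, ortho to Br) is the more acidic free phenol and reacts first.

Step 2
Reactants: 2 2-bromo-4-formyl-5-hydroxyphenyl pivalate; 3 tributyl(3-methylbut-2-en-1-yl)stannane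
Product: 4 4-formyl-5-hydroxy-2-(3-methylbut-2-en-1-yl)phenyl pivalate
Conditions: Pd(PPh3)4 (5 mol%), DMF (degassed), 90 °C
Reagents that add atoms: none
Why: Migita–Kosugi–Stille coupling at the C–Br bond under neutral conditions that leave phenol, aldehyde and pivalate alone; reductive elimination from the less hindered σ-prenyl terminus gives the linear prenyl arene.

Step 3
Reactants: 5 2-hydroxy-4-methoxybenzoic acid
Product: 7 2-(allyloxy)-4-methoxybenzoic acid, via allyl 2-(allyloxy)-4-methoxybenzoate 6 (not isolated)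
Conditions: allyl bromide (2.5 equiv), K2CO3 (3 equiv), DMF, 60 °C; then 2 M NaOH, MeOH, 60 °C; HCl to pH 2
Reagents that add atoms: allyl bromide, C=CCBr; sodium hydroxide, [Na+].[OH-] (O of the CO2H)
Why: Williamson O-allylation of phenol and carboxylate, then saponification of the allyl ester only, since the aryl allyl ether is stable to hydroxide.

Step 4
Reactants: 7 2-(allyloxy)-4-methoxybenzoic acid; 4 4-formyl-5-hydroxy-2-(3-methylbut-2-en-1-yl)phenyl pivalate
Product: 9 2-formyl-4-(3-methylbut-2-en-1-yl)-5-(pivaloyloxy)phenyl 2-(allyloxy)-4-methoxybenzoate, via 2-(allyloxy)-4-methoxybenzoyl chloride 8 (not isolated)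
Conditions: (COCl)2 (1.3 equiv), DMF (cat.), CH2Cl2, 0 → 23 °C, evaporate; then 4 (0.95 equiv), Et3N (2 equiv), DMAP (10 mol%), CH2Cl2, 0 → 23 °C
Reagents that add atoms: oxalyl chloride, O=C(Cl)C(=O)Cl (Cl of intermediate 8 only)
Why: Acid chloride formation (Vilsmeier-type activation) followed by DMAP-catalysed O-acylation of the salicylaldehyde phenol (nucleophilic acyl substitution); allyl ether, prenyl group and pivalate are inert.

Step 5
Reactants: 9 2-formyl-4-(3-methylbut-2-en-1-yl)-5-(pivaloyloxy)phenyl 2-(allyloxy)-4-methoxybenzoate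
Product: 10 2-(dimethoxymethyl)-4-(3-methylbut-2-en-1-yl)-5-(pivaloyloxy)phenyl 2-(allyloxy)-4-methoxybenzoate
Conditions: MeOSiMe3 (3 equiv), TMSOTf (5 mol%), CH2Cl2, −78 → −40 °C; pyridine quench
Reagents that add atoms: methoxytrimethylsilane, CO[Si](C)(C)C
Why: Noyori acetalisation; it is aprotic and cold with no free methanol, so the ester groups and both alkenes survive, and formation of the disiloxane drives it to completion.

Step 6
Reactants: 10 2-(dimethoxymethyl)-4-(3-methylbut-2-en-1-yl)-5-(pivaloyloxy)phenyl 2-(allyloxy)-4-methoxybenzoate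
Product: 13 2-[2-(allyloxy)-4-methoxyphenyl]-3-methoxy-5-(3-methylbut-2-en-1-yl)-1-benzofuran-6-yl pivalate, via ({2-[(2-allyloxy-4-methoxybenzoyl)oxy]-5-(3-methylbut-2-en-1-yl)-4-(pivaloyloxy)phenyl}(methoxy)methyl)triphenylphosphonium triflate 11 (not isolated), via 2-[methoxy(triphenyl-λ5-phosphanylidene)methyl]-4-(3-methylbut-2-en-1-yl)-5-(pivaloyloxy)phenyl 2-(allyloxy)-4-methoxybenzoate 12 (not isolated)
Conditions: PPh3 (1.15 equiv), TMSOTf (1.1 equiv), CH2Cl2, −78 → 0 °C; evaporate; KHMDS (1.15 equiv), THF, −78 → 60 °C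
Reagents that add atoms: triphenylphosphine, c1ccc(cc1)P(c1ccccc1)c1ccccc1 (in 11 and 12 only); trimethylsilyl trifluoromethanesulfonate, C[Si](C)(C)OS(=O)(=O)C(F)(F)F (triflate counter-ion of 11 only)
Why: Proposed new method: an acetal-to-ylide/ester Wittig benzannulation — TMSOTf ionises the aryl acetal to a methoxycarbenium ion (stabilised by the para-oxygen) that PPh3 traps as the α-methoxybenzylphosphonium salt 11 with loss of MeOSiMe3; KHMDS then gives the non-stabilised, strongly nucleophilic α-methoxybenzylidene ylide 12, which adds 5-exo to the adjacent activated aryl ester carbonyl, and the oxaphosphetane collapses with loss of Ph3P=O to form the C2=C3 bond and close the furan ring with the acetal OMe ending up as the C3–OMe (if the tetrahedral intermediate first expels the phenoxide, the C-acylated phosphonium has no α-H and is expected to re-close to the same oxaphosphetane); the closest known reaction types are the intramolecular Wittig benzofuran synthesis from o-acyloxybenzylphosphonium salts and the formation of α-alkoxyalkylphosphonium salts from acetals, a phosphine and a silyl triflate, but an α-alkoxy ylide has not been used in an ester Wittig to make a 3-alkoxybenzofuran.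

Step 7
Reactants: 13 2-[2-(allyloxy)-4-methoxyphenyl]-3-methoxy-5-(3-methylbut-2-en-1-yl)-1-benzofuran-6-yl pivalate
Product: 14 2-(2-hydroxy-4-methoxyphenyl)-3-methoxy-5-(3-methylbut-2-en-1-yl)-1-benzofuran-6-ol
Conditions: Pd(PPh3)4 (5 mol%), K2CO3 (0.5 equiv), MeOH–THF (degassed), 23 → 45 °C; aq. NH4Cl
Reagents that add atoms: none
Why: One-pot Tsuji–Trost deallylation of the aryl allyl ether (methanol as allyl acceptor) and base-catalysed methanolysis (Zemplén-type transesterification) of the aryl pivalate; the C-prenyl group, the methyl ethers and the 3-methoxybenzofuran are inert, and there is no stereocentre to scramble.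

**Compound list**
1 | 5-bromo-2,4-dihydroxybenzaldehyde | O=Cc1cc(Br)c(O)cc1O | starting material
2 | 2-bromo-4-formyl-5-hydroxyphenyl pivalate | O=Cc1cc(Br)c(OC(=O)C(C)(C)C)cc1O | intermediate
3 | tributyl(3-methylbut-2-en-1-yl)stannane | CCCC[Sn](CCCC)(CCCC)CC=C(C)C | starting material
4 | 4-formyl-5-hydroxy-2-(3-methylbut-2-en-1-yl)phenyl pivalate | O=Cc1cc(CC=C(C)C)c(OC(=O)C(C)(C)C)cc1O | intermediate
5 | 2-hydroxy-4-methoxybenzoic acid | COc1ccc(C(=O)O)c(O)c1 | starting material
6 | allyl 2-(allyloxy)-4-methoxybenzoate | COc1ccc(C(=O)OCC=C)c(OCC=C)c1 | intermediate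
7 | 2-(allyloxy)-4-methoxybenzoic acid | COc1ccc(C(=O)O)c(OCC=C)c1 | intermediate
8 | 2-(allyloxy)-4-methoxybenzoyl chloride | COc1ccc(C(Cl)=O)c(OCC=C)c1 | intermediate
9 | 2-formyl-4-(3-methylbut-2-en-1-yl)-5-(pivaloyloxy)phenyl 2-(allyloxy)-4-methoxybenzoate | O=Cc1cc(CC=C(C)C)c(OC(=O)C(C)(C)C)cc1OC(=O)c1ccc(OC)cc1OCC=C | intermediate
10 | 2-(dimethoxymethyl)-4-(3-methylbut-2-en-1-yl)-5-(pivaloyloxy)phenyl 2-(allyloxy)-4-methoxybenzoate | COC(OC)c1cc(CC=C(C)C)c(OC(=O)C(C)(C)C)cc1OC(=O)c1ccc(OC)cc1OCC=C | intermediate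
11 | ({2-[(2-allyloxy-4-methoxybenzoyl)oxy]-5-(3-methylbut-2-en-1-yl)-4-(pivaloyloxy)phenyl}(methoxy)methyl)triphenylphosphonium triflate (racemic; the centre is lost in the next stage) | COC(c1cc(CC=C(C)C)c(OC(=O)C(C)(C)C)cc1OC(=O)c1ccc(OC)cc1OCC=C)[P+](c1ccccc1)(c1ccccc1)c1ccccc1.[O-]S(=O)(=O)C(F)(F)F | intermediate
12 | 2-[methoxy(triphenyl-λ5-phosphanylidene)methyl]-4-(3-methylbut-2-en-1-yl)-5-(pivaloyloxy)phenyl 2-(allyloxy)-4-methoxybenzoate (ylide) | COC(=P(c1ccccc1)(c1ccccc1)c1ccccc1)c1cc(CC=C(C)C)c(OC(=O)C(C)(C)C)cc1OC(=O)c1ccc(OC)cc1OCC=C | intermediate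
13 | 2-[2-(allyloxy)-4-methoxyphenyl]-3-methoxy-5-(3-methylbut-2-en-1-yl)-1-benzofuran-6-yl pivalate | COc1ccc(-c2oc3cc(OC(=O)C(C)(C)C)c(CC=C(C)C)cc3c2OC)c(OCC=C)c1 | intermediate
14 | 2-(2-hydroxy-4-methoxyphenyl)-3-methoxy-5-(3-methylbut-2-en-1-yl)-1-benzofuran-6-ol (achiral) | COc1ccc(-c2oc3cc(O)c(CC=C(C)C)cc3c2OC)c(O)c1 | target

**Step count and risks**
Total steps: 7. Longest linear sequence: 6 (steps 1, 2, 4, 5, 6, 7); the ring-B branch (steps 3, 4, 5, 6, 7) is 5.

Steps most likely to fail: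

Step 6 (the proposed new step). The α-methoxy ylide must form a tetrasubstituted enol-ether double bond on an ester carbonyl, and ester cleavage by the ylide or base could compete. The fallback uses known chemistry only; it sets out from 4 and 7 and comes back to the route at 13. Acid 7 is reduced with LiAlH4 (THF, 0 °C) to [2-(allyloxy)-4-methoxyphenyl]methanol F1. Mitsunobu etherification of phenol 4 with F1 (PPh3, DIAD, THF, 0 → 23 °C) gives 5-{[2-(allyloxy)-4-methoxybenzyl]oxy}-4-formyl-2-(3-methylbut-2-en-1-yl)phenyl pivalate F2. Pinnick oxidation (NaClO2, NaH2PO4, excess 2-methyl-2-butene, t-BuOH/H2O) gives 2-{[2-(allyloxy)-4-methoxybenzyl]oxy}-5-(3-methylbut-2-en-1-yl)-4-(pivaloyloxy)benzoic acid F3, and MeI/K2CO3 in DMF gives methyl 2-{[2-(allyloxy)-4-methoxybenzyl]oxy}-5-(3-methylbut-2-en-1-yl)-4-(pivaloyloxy)benzoate F4. LDA (THF, −78 → 0 °C) deprotonates the α-aryloxybenzylic position and the anion acylates on the neighbouring methyl ester (Dieckmann/Claisen-type ring closure) to give 2-[2-(allyloxy)-4-methoxyphenyl]-5-(3-methylbut-2-en-1-yl)-3-oxo-2,3-dihydro-1-benzofuran-6-yl pivalate F5 (racemic, enolisable at C2). O-Methylation of its enolate (Me2SO4, K2CO3, acetone, reflux) gives 13.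

Step 2 (Stille prenylation). Risks are partial γ-coupling to the reverse-prenyl isomer and slow transfer of the hindered prenyl group next to the acyloxy substituent. The fallback sets out from 2 and comes back at 4. Stille coupling with allyltributylstannane (Pd2(dba)3, tri(2-furyl)phosphine, DMF, 80 °C), which has no α/γ ambiguity, gives 2-allyl-4-formyl-5-hydroxyphenyl pivalate F6. Olefin cross-metathesis with 2-methyl-2-butene (Grubbs II, 5 mol%, CH2Cl2/2-methyl-2-butene, 40 °C) then turns the allyl group into the prenyl group of 4.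

Step 5 (acetalisation beside the aryl ester). The neighbouring aroyloxy group can take part in the oxocarbenium chemistry, leading to acyl transfer or incomplete conversion. The fallback reverses the order so that no acetal of an ester-bearing aldehyde is needed; it sets out from 4 (with acid chloride 8) and comes back at 12. Aldehyde 4 is treated with PPh3·HBF4 and HC(OMe)3 in MeCN at 23 °C to give [(2-hydroxy-5-(3-methylbut-2-en-1-yl)-4-(pivaloyloxy)phenyl)(methoxy)methyl]triphenylphosphonium tetrafluoroborate F7 (racemic). O-Acylation of its phenol with 8 (Et3N, CH2Cl2, 0 °C) gives ({2-[(2-allyloxy-4-methoxybenzoyl)oxy]-5-(3-methylbut-2-en-1-yl)-4-(pivaloyloxy)phenyl}(methoxy)methyl)triphenylphosphonium tetrafluoroborate F8 (racemic), and KHMDS in THF converts it into ylide 12, from which step 6 continues.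

**Further compounds**
F1 | step 6 | [2-(allyloxy)-4-methoxyphenyl]methanol | COc1ccc(CO)c(OCC=C)c1
F2 | step 6 | 5-{[2-(allyloxy)-4-methoxybenzyl]oxy}-4-formyl-2-(3-methylbut-2-en-1-yl)phenyl pivalate | O=Cc1cc(CC=C(C)C)c(OC(=O)C(C)(C)C)cc1OCc1ccc(OC)cc1OCC=C
F3 | step 6 | 2-{[2-(allyloxy)-4-methoxybenzyl]oxy}-5-(3-methylbut-2-en-1-yl)-4-(pivaloyloxy)benzoic acid | OC(=O)c1cc(CC=C(C)C)c(OC(=O)C(C)(C)C)cc1OCc1ccc(OC)cc1OCC=C
F4 | step 6 | methyl 2-{[2-(allyloxy)-4-methoxybenzyl]oxy}-5-(3-methylbut-2-en-1-yl)-4-(pivaloyloxy)benzoate | COC(=O)c1cc(CC=C(C)C)c(OC(=O)C(C)(C)C)cc1OCc1ccc(OC)cc1OCC=C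
F5 | step 6 | 2-[2-(allyloxy)-4-methoxyphenyl]-5-(3-methylbut-2-en-1-yl)-3-oxo-2,3-dihydro-1-benzofuran-6-yl pivalate (racemic) | O=C1C(c2ccc(OC)cc2OCC=C)Oc2cc(OC(=O)C(C)(C)C)c(CC=C(C)C)cc21
F6 | step 2 | 2-allyl-4-formyl-5-hydroxyphenyl pivalate | O=Cc1cc(CC=C)c(OC(=O)C(C)(C)C)cc1O
F7 | step 5 | [(2-hydroxy-5-(3-methylbut-2-en-1-yl)-4-(pivaloyloxy)phenyl)(methoxy)methyl]triphenylphosphonium tetrafluoroborate (racemic) | COC(c1cc(CC=C(C)C)c(OC(=O)C(C)(C)C)cc1O)[P+](c1ccccc1)(c1ccccc1)c1ccccc1.F[B-](F)(F)F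
F8 | step 5 | ({2-[(2-allyloxy-4-methoxybenzoyl)oxy]-5-(3-methylbut-2-en-1-yl)-4-(pivaloyloxy)phenyl}(methoxy)methyl)triphenylphosphonium tetrafluoroborate (racemic) | COC(c1cc(CC=C(C)C)c(OC(=O)C(C)(C)C)cc1OC(=O)c1ccc(OC)cc1OCC=C)[P+](c1ccccc1)(c1ccccc1)c1ccccc1.F[B-](F)(F)F
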